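**Retrosynthetic overview**
1. The target is a bicyclic 4-pyranone. Ring A is O1/C2/C3/C4/C4a/C8a, ring B is C4a/C5–C8/C8a with a 5S carbinol, and C2 carries a C17 chain (C1′–C17′, Z-alkene C12′=C13′). The alkene travels as an alkyne and is set last by Lindlar semi-hydrogenation.
2. The key disconnection is C7′–C8′. It is made by an anodic decarboxylative radical cross-coupling (mixed Kolbe electrolysis) of the unprotected hydroxy acid (core + C1′–C7′ + CO2H) with undec-6-ynoic acid (C8′–C17′ + CO2H). The two carboxyl groups are the only activators and leave as CO2.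
3. Enabling feature: C7′ and C8′ lie inside the unbranched (CH2)11 stretch as primary CH2 carbons with no α-heteroatom or branch. C7′ is seven CH2 groups from ring A and C8′ is four CH2 groups from C12′≡C13′. Both radicals should therefore couple rather than oxidise or cyclise, and the electron-poor ring A and the C5–OH are harder to oxidise than a carboxylate.
4. Ring order: ring B is bought as cyclohexane-1,3-dione. C4–C4a comes from acylketene C-acylation, and ring A (O1–C2) is closed by an acid cyclodehydration that also frees the carboxyl group. C5 is set by asymmetric transfer hydrogenation.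
5. Undec-6-ynoic acid is made in one step from hept-6-ynoic acid and 1-iodobutane.

Key step: step 6

Assumption: azelaic acid mono-tert-butyl ester (a catalogue linker building block) and hept-6-ynoic acid are taken as purchasable. Side-chain locants count from the carbon attached to C2.

Step 1
Reactants: 1 azelaic acid mono-tert-butyl ester [9-(tert-butoxy)-9-oxononanoic acid]; 2 Meldrum's acid
Product: 3 acyl Meldrum's acid [tert-butyl 9-(2,2-dimethyl-4,6-dioxo-1,3-dioxan-5-ylidene)-9-hydroxynonanoate]
Conditions: DCC, DMAP, CH2Cl2, 0 °C → rt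
Reagents that add atoms: none
Why: Carbodiimide activation followed by C-acylation of the strongly C–H-acidic Meldrum's acid (Oikawa–Yonemitsu acylation) should give the enolised acyl Meldrum's acid, and the tert-butyl ester is inert to DCC/DMAP.

Step 2
Reactants: 3 acyl Meldrum's acid; 4 cyclohexane-1,3-dione
Product: 7 β-triketone [tert-butyl 11-(2-hydroxy-6-oxocyclohex-1-en-1-yl)-9,11-dioxoundecanoate], via acylketene 5 (not isolated), via enol ester 6 (not isolated)
Conditions: PhMe, 100 °C; then Et3N, DMAP (20 mol%), rt
Reagents that add atoms: none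
Why: Thermal retro-[4+2] fragmentation of 3 (loss of acetone and CO2) releases acylketene 5, which acylates the enol of 4, and the DMAP/Et3N-mediated O→C acyl migration known from 2-acylcyclohexane-1,3-dione synthesis (and from C-acetoacetylation of cyclic 1,3-diones with diketene) should drain enol ester 6 into the chelated β-triketone 7 as the thermodynamic sink.

Step 3
Reactants: 7 β-triketone
Product: 9 keto acid [8-(4,5-dioxo-5,6,7,8-tetrahydro-4H-chromen-2-yl)octanoic acid], via pyranone tert-butyl ester 8 (not isolated)
Conditions: TFA/CH2Cl2 1:1, rt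
Reagents that add atoms: none
Why: Acid cyclodehydration of a 1,3,5-tricarbonyl array to a 4-pyranone (6-exo-trig attack of the ring-B enol oxygen on the side-chain ketone, then loss of water, both conceivable O-closures giving the same O1 bridge) and E1 cleavage of a tert-butyl ester are both classical TFA reactions, so one operation should close ring A and unmask the carboxyl handle.

Step 4
Reactants: 9 keto acid
Product: 10 hydroxy acid [8-[(5S)-5-hydroxy-4-oxo-5,6,7,8-tetrahydro-4H-chromen-2-yl]octanoic acid]
Conditions: RuCl[(S,S)-TsDPEN](p-cymene) (1 mol%), HCO2H/Et3N 5:2, EtOAc, 35 °C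
Reagents that add atoms: none
Why: In this Noyori–Ikariya asymmetric transfer hydrogenation of a tetralone/chromanone-type ketone, the CH/π contact between the η6-arene of the (S,S)-catalyst and the flat ring A makes ring A the "aryl" group, so hydride should add to the Re face of C5 and set 5S, while the doubly vinylogous C4 carbonyl, the ring double bonds and the free carboxyl group are untouched in the formic acid medium.

Step 5
Reactants: 11 hept-6-ynoic acid; 12 1-iodobutane
Product: 14 undec-6-ynoic acid, via dilithio hept-6-ynoate 13 (not isolated)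
Conditions: n-BuLi (2.1 equiv), THF/DMPU, −78 → 0 °C; 12, 0 °C → rt; aq. HCl
Reagents that add atoms: none
Why: SN2 alkylation of the carboxylate/acetylide dianion of an ω-alkynoic acid with a primary iodide in a dipolar cosolvent is standard acetylide chemistry, the carboxylate being too weak a nucleophile to compete.

Step 6
Reactants: 10 hydroxy acid; 14 undec-6-ynoic acid (5 equiv)
Product: 17 alkynyl carbinol [(5S)-2-(heptadec-12-yn-1-yl)-5-hydroxy-5,6,7,8-tetrahydro-4H-chromen-4-one], via chromenonylheptyl radical 15 (not isolated), via dec-5-ynyl radical 16 (not isolated)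
Conditions: NaOMe (5 mol% of total acid), MeOH, smooth Pt anode / stainless-steel cathode, undivided cell, constant current ca. 200 mA cm⁻², 15–20 °C, ca. 1.3 F per mol of total acid, stopped while still weakly acidic
Reagents that add atoms: none
Why: In this mixed Kolbe electrolysis both carboxylates are oxidised by one electron at the platinum anode and lose CO2 inside the carboxylate-covered electrode layer, and the primary radicals 15 and 16 combine to form the C7′–C8′ bond while carboxyl protons are reduced to H2 at the cathode. The closest known reaction type is the mixed Kolbe coupling of alkynoic or alkenoic acids with ω-functionalised (ester, keto, hydroxy) alkanoic acids, long used for pheromone and fatty-acid chains. No ring is closed and no stereocentre is created, and the remote C5 carbinol centre takes no part, so its configuration should be carried through. Radical rather than cation chemistry is secured because both radical carbons are unbranched primary CH2 groups without an α-heteroatom, which on smooth Pt at high current density in weakly acidic MeOH couple instead of being oxidised further (Hofer–Moest pathway). Cross- versus homo-coupling is statistical and is steered by the excess of cheap 14, so that radical 15 should mostly meet 16, and the main by-product of that excess is an apolar hydrocarbon easily separated from polar 17 on silica. Escape routes are closed by design: the alkyne in 16 makes 5-exo cyclisation roughly an order of magnitude slower than for the hex-5-enyl radical that the Z-alkene would give, 15 could reach C2/C3 of ring A only through eight- or nine-membered transition states, the electron-poor pyranone and the secondary carbinol are harder to oxidise than adsorbed carboxylate (the solvent is itself an alcohol), and the steel cathode avoids cathodic hydrogenation of the alkyne.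

Step 7
Reactants: 17 alkynyl carbinol
Product: 18 target [(5S)-2-[(12Z)-heptadec-12-en-1-yl]-5-hydroxy-5,6,7,8-tetrahydro-4H-chromen-4-one]
Conditions: H2 (1 atm), Lindlar catalyst (Pd/CaCO3, Pb-poisoned), quinoline, EtOAc, rt, stopped after 1 equiv H2
Reagents that add atoms: none
Why: Lindlar semi-hydrogenation delivers both hydrogens syn from the poisoned Pd surface and should give the Z-alkene, while ring A and the C5 carbinol are inert to this deactivated catalyst.

**Compound list**
1 | azelaic acid mono-tert-butyl ester, 9-(tert-butoxy)-9-oxononanoic acid | CC(C)(C)OC(=O)CCCCCCCC(=O)O | starting material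
2 | Meldrum's acid, 2,2-dimethyl-1,3-dioxane-4,6-dione | CC1(C)OC(=O)CC(=O)O1 | starting material
3 | tert-butyl 9-(2,2-dimethyl-4,6-dioxo-1,3-dioxan-5-ylidene)-9-hydroxynonanoate | CC(C)(C)OC(=O)CCCCCCCC(O)=C1C(=O)OC(C)(C)OC1=O | intermediate
4 | cyclohexane-1,3-dione | O=C1CCCC(=O)C1 | starting material
5 | acylketene, tert-butyl 9,11-dioxoundec-10-enoate | CC(C)(C)OC(=O)CCCCCCCC(=O)C=C=O | intermediate
6 | enol ester, 11-tert-butyl 1-(3-oxocyclohex-1-en-1-yl) 3-oxoundecanedioate | CC(C)(C)OC(=O)CCCCCCCC(=O)CC(=O)OC1=CC(=O)CCC1 | intermediate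
7 | tert-butyl 11-(2-hydroxy-6-oxocyclohex-1-en-1-yl)-9,11-dioxoundecanoate | CC(C)(C)OC(=O)CCCCCCCC(=O)CC(=O)C1=C(O)CCCC1=O | intermediate
8 | tert-butyl 8-(4,5-dioxo-5,6,7,8-tetrahydro-4H-chromen-2-yl)octanoate | CC(C)(C)OC(=O)CCCCCCCc1cc(=O)c2c(o1)CCCC2=O | intermediate
9 | 8-(4,5-dioxo-5,6,7,8-tetrahydro-4H-chromen-2-yl)octanoic acid | OC(=O)CCCCCCCc1cc(=O)c2c(o1)CCCC2=O | intermediate
10 | 8-[(5S)-5-hydroxy-4-oxo-5,6,7,8-tetrahydro-4H-chromen-2-yl]octanoic acid | OC(=O)CCCCCCCc1cc(=O)c2c(o1)CCC[C@@H]2O | intermediate
11 | hept-6-ynoic acid | C#CCCCCC(=O)O | starting material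
12 | 1-iodobutane | CCCCI | starting material
13 | dilithio hept-6-ynoate (lithium carboxylate, lithium acetylide) | [Li]C#CCCCCC(=O)O[Li] | intermediate
14 | undec-6-ynoic acid | CCCCC#CCCCCC(=O)O | intermediate
15 | 7-[(5S)-5-hydroxy-4-oxo-5,6,7,8-tetrahydro-4H-chromen-2-yl]heptyl radical | [CH2]CCCCCCc1cc(=O)c2c(o1)CCC[C@@H]2O | intermediate
16 | dec-5-yn-1-yl radical | [CH2]CCCC#CCCCC | intermediate
17 | (5S)-2-(heptadec-12-yn-1-yl)-5-hydroxy-5,6,7,8-tetrahydro-4H-chromen-4-one | CCCCC#CCCCCCCCCCCCc1cc(=O)c2c(o1)CCC[C@@H]2O | intermediate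
18 | (5S)-2-[(12Z)-heptadec-12-en-1-yl]-5-hydroxy-5,6,7,8-tetrahydro-4H-chromen-4-one | CCCC/C=C\CCCCCCCCCCCc1cc(=O)c2c(o1)CCC[C@@H]2O | target

Total step count: 7. Longest linear sequence: 6 (steps 1, 2, 3, 4, 6, 7).

**Steps most likely to fail**

**Step 6 (mixed Kolbe coupling).**
- Risks: homo-coupling and disproportionation may consume the minor acid. The alkynyl radical may undergo 5-exo-dig cyclisation before coupling. The C5 carbinol may be oxidised at the anode, or the anode may passivate.
- The fallback sets out from 9 and comes back at 17. It makes only the chromenone half a radical and turns the alkynyl half into a carbanion equivalent.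
- Keto acid 9 is condensed with N-hydroxyphthalimide (DIC, cat. DMAP, CH2Cl2) to the redox-active ester 1,3-dioxoisoindolin-2-yl 8-(4,5-dioxo-5,6,7,8-tetrahydro-4H-chromen-2-yl)octanoate F1.
- Commercial dec-5-yn-1-ol is converted by an Appel reaction (CBr4, PPh3) into 1-bromodec-5-yne F2. Mg in THF then gives dec-5-ynylmagnesium bromide F3, and ZnCl2 (0.5 equiv) gives bis(dec-5-ynyl)zinc F4.
- Nickel-catalysed decarboxylative alkyl–alkyl cross-coupling of F1 with F4 (NiCl2·glyme, 4,4′-di-tert-butyl-2,2′-bipyridine, THF/DMF, rt) should form the same C7′–C8′ bond and give 2-(heptadec-12-yn-1-yl)-7,8-dihydro-4H-chromene-4,5(6H)-dione F5.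
- The C5 ketone of F5 is reduced under the conditions of step 4 to give 17.

**Step 2 (acylketene C-acylation).**
- Risks: acylation may stop at oxygen, the enol ester may close in the Pechmann sense to the isomeric 2-pyranone, or the acylketene may dimerise.
- The fallback sets out from 3 and comes back at 9. It masks the β-ketone so that plain carbodiimide C-acylation of cyclohexane-1,3-diones can be used.
- Heating 3 with benzyl alcohol in toluene gives 1-benzyl 11-tert-butyl 3-oxoundecanedioate F6.
- Noyori ketalisation (1,2-bis(trimethylsilyloxy)ethane, cat. TMSOTf, CH2Cl2, −78 → −20 °C) gives benzyl 2-[2-(8-tert-butoxy-8-oxooctyl)-1,3-dioxolan-2-yl]acetate F7.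
- Hydrogenolysis (H2, Pd/C, EtOAc) gives 2-[2-(8-tert-butoxy-8-oxooctyl)-1,3-dioxolan-2-yl]acetic acid F8.
- Coupling with 4 (DCC, DMAP, CH2Cl2; O-acylation then DMAP-induced O→C shift) gives tert-butyl 8-{2-[2-(2-hydroxy-6-oxocyclohex-1-en-1-yl)-2-oxoethyl]-1,3-dioxolan-2-yl}octanoate F9.
- Moist TFA/CH2Cl2 then removes the ketal, closes ring A and cleaves the tert-butyl ester to give 9.

**Step 4 (asymmetric transfer hydrogenation).**
- Risks: hydride transfer to the vinylogous-ester-type C5 carbonyl may be sluggish, the C4/C5 1,3-dicarbonyl unit may chelate ruthenium, or facial selectivity may be poor.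
- The fallback sets out from 9 and comes back at 10. It uses stoichiometric borane under oxazaborolidine control, which requires the acid to be masked.
- Treating 9 with TMSCHN2 (PhMe/MeOH) gives methyl 8-(4,5-dioxo-5,6,7,8-tetrahydro-4H-chromen-2-yl)octanoate F10.
- Corey–Bakshi–Shibata reduction ((R)-Me-CBS, catecholborane, PhMe, −78 °C, with the α-substituted enone carbon C4a as the large group) should give methyl 8-[(5S)-5-hydroxy-4-oxo-5,6,7,8-tetrahydro-4H-chromen-2-yl]octanoate F11.
- Saponification of F11 (LiOH, THF/H2O, 0 °C, then mild acidification) gives 10.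

**Further compounds**
F1 | step 6 | 1,3-dioxoisoindolin-2-yl 8-(4,5-dioxo-5,6,7,8-tetrahydro-4H-chromen-2-yl)octanoate | O=C(CCCCCCCc1cc(=O)c2c(o1)CCCC2=O)ON1C(=O)c2ccccc2C1=O
F2 | step 6 | 1-bromodec-5-yne | CCCCC#CCCCCBr
F3 | step 6 | dec-5-ynylmagnesium bromide | CCCCC#CCCCC[Mg]Br
F4 | step 6 | bis(dec-5-ynyl)zinc | CCCCC#CCCCC[Zn]CCCCC#CCCCC
F5 | step 6 | 2-(heptadec-12-yn-1-yl)-7,8-dihydro-4H-chromene-4,5(6H)-dione | CCCCC#CCCCCCCCCCCCc1cc(=O)c2c(o1)CCCC2=O
F6 | step 2 | 1-benzyl 11-tert-butyl 3-oxoundecanedioate | CC(C)(C)OC(=O)CCCCCCCC(=O)CC(=O)OCc1ccccc1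
F7 | step 2 | benzyl 2-[2-(8-tert-butoxy-8-oxooctyl)-1,3-dioxolan-2-yl]acetate | CC(C)(C)OC(=O)CCCCCCCC1(CC(=O)OCc2ccccc2)OCCO1
F8 | step 2 | 2-[2-(8-tert-butoxy-8-oxooctyl)-1,3-dioxolan-2-yl]acetic acid | CC(C)(C)OC(=O)CCCCCCCC1(CC(=O)O)OCCO1
F9 | step 2 | tert-butyl 8-{2-[2-(2-hydroxy-6-oxocyclohex-1-en-1-yl)-2-oxoethyl]-1,3-dioxolan-2-yl}octanoate | CC(C)(C)OC(=O)CCCCCCCC1(CC(=O)C2=C(O)CCCC2=O)OCCO1
F10 | step 4 | methyl 8-(4,5-dioxo-5,6,7,8-tetrahydro-4H-chromen-2-yl)octanoate | COC(=O)CCCCCCCc1cc(=O)c2c(o1)CCCC2=O
F11 | step 4 | methyl 8-[(5S)-5-hydroxy-4-oxo-5,6,7,8-tetrahydro-4H-chromen-2-yl]octanoate | COC(=O)CCCCCCCc1cc(=O)c2c(o1)CCC[C@@H]2O
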